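- Read J over Z in the earlier runs before you touch the flask, as I did when I took it over.

| flask | Z | X | remark | time |
|---|---|---|---|---|
| elm | 0.050 M (fed, over 30 min) | 4.2 equiv | run made earlier |  |
| birch | 0.050 M (fed, over 30 min) | 6.6 equiv | run made earlier |  |
| cedar | 0.10 M (fed, over 30 min) | 3 equiv | run made earlier |  |
| flask | 0.050 M (fed, over 30 min) | 3.00 equiv |  | 4.0 d |

- elm (time / d: J / %, Z / %): 0.0208: 32.0, 34.1; 0.0556: 38.0, 16.1; 0.167: 32.8, 14.8; 0.417: 27.4, 13.5; 1.04: 21.4, 13.3; 2.50: 20.3, 12.6
- birch (time / d: J / %, Z / %): 0.0208: 43.9, 22.5; 0.0556: 49.8, 8.8; 0.167: 42.6, 7.1; 0.417: 32.5, 7.1; 1.04: 25.7, 6.5; 2.50: 24.5, 6.4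
- cedar (time / d: J / %, Z / %): 0.0208: 27.7, 32.6; 0.0833: 28.3, 21.8; 0.250: 23.8, 20.8; 0.833: 18.3, 20.2; 2.50: 16.8, 19.9

(each reading ± 0.5 percentage points)

- the earlier runs were read with a standard deviation of 0.5 percentage points
- steps under discussion: Z + X <-> G + D; D + X <-> G + J; J <-> L; J -> E
- percentages count the whole charge, also what has not yet gone in

- time, not beyond 4.0 d, at which the flask holds most J
- the amount of J, in percent of the Z charged, at that time

- Each exchange swaps one ligand for one, so in the ratio of forward to back rate both time and concentration cancel. I therefore carried J over Z, which I called the balance quotient (part of the reaction quotient), from cedar to the flask, since both had the same equivalents of X.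
- At its highest reading of J, cedar gave 28.3% over 21.8%, a quotient of 1.30. I expected that quotient at the flask's crest, with J near cedar's reading. The quotient holds no time, so I named no hour.
- Don't leave the flask standing past the crest: cedar's J fell to 16.8% with its Z read at 19.9%, a last quotient of 0.844.
- Birch's last quotient read 3.83; birch and cedar differ in charge as well as in X, but I took the charge to cancel as above, so against cedar I read the quotient as rising with equivalents of X to the power 1.92.
- The forecast, that the flask should “share cedar's quasi-equilibrium”, gave 27.5% at 1.9 h.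
- The flask gave 30.1% of J at 1.00 h.

    Z + X ⇌ G + D (K = 1.20, k = 0.613 M⁻¹ min⁻¹)
    D + X ⇌ G + J (K = 0.390, k = 0.666 M⁻¹ min⁻¹)
    J ⇌ L (K = 1.80, k = 0.00175 min⁻¹)
    J → E (k = 4.90 × 10⁻⁵ min⁻¹)

- At that time the flask held J 30.1% over Z 23.1%, a quotient of 1.30, against cedar's 1.30. The run without the falling back of G + J to D + X reached 77.5% instead of 30.1%, the largest single effect on the highest J. For a neighbour flask with 1.80 equiv of X, cedar's last quotient and the power gave 0.317, and that neighbour ended at 4.00 d with J 10.5% over Z 33.9%, a quotient of 0.310.

The earlier runs and the new flask are simulated with constants of no real substance, and the scatter is random.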